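A leftover opens the reckoning. If each side product A takes up one reagent, the 47 % of substrate turned into it by 4.00 min in the alder run leaves 0.0397 M of the 0.075 M reagent.

- alder: substrate 0.075 M; reagent 0.075 M; run made earlier
- flask: substrate 0.050 M; reagent 0.0750 M; time 40 min

alder run (percent of the substrate charged)

| time / min | target / % | side product A / % |
|---|---|---|
| 0.500 | 6 | 16 |
| 1.00 | 18 | 23 |
| 1.50 | 23 | 33 |
| 2.50 | 32 | 39 |
| 3.00 | 35 | 40 |
| 4.00 | 38 | 47 |

(readings scatter by 2 percentage points)

Asked is the share of target in target plus side product A for a flask charged with 0.050 M substrate and 0.0750 M reagent, at 2.0 s, 1.0 min and 40 min. Readings scatter by 2 percentage points.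

Suppose target forms without reagent and side product A with it. Reagent in the alder run then averaged 0.0574 M, while target stood to side product A as 38 % to 47 %. That gives 0.0464 M, a reading with the readings' scatter: the crossing level, the reagent concentration at which both products grow equally fast (a selectivity factor in concentration units).

The new flask has two extreme versions. With reagent held at its charge, the share is 38.2 %. With the whole substrate charge going to side product A, reagent ends at 0.0250 M, where the share of what forms is 65.0 %. This reckoning expects the flask's share at 40 min between them, the first lower than the second.

One step from the first extreme puts mean reagent at 0.0596 M, so this reckoning commits to 43.8 % at 40 min. At 1.0 min it stays near 38.2 %. The first alder reading has target lower against side product A than the last one, and if that ratio of target to side product A grows in proportion to time, this reckoning puts it at about 0.0250 at 2.0 s.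

The forecast differs in its ground, “the split seems independent of concentration”, and gave 20 %, 43 % and 45 %.

The flask gives 4.31 %, 37.5 % and 47.1 %.

    substrate + reagent → side product A (k = 0.0890 L mol⁻¹ s⁻¹)
    substrate ⇌ intermediate A (K = 0.320, k = 0.0120 s⁻¹)
    reagent + intermediate A ⇌ intermediate B (K = 7.30 L mol⁻¹, k = 0.120 L mol⁻¹ s⁻¹)
    intermediate B → intermediate C (k = 0.00880 s⁻¹)
    intermediate A → target (k = 0.0260 s⁻¹)
    reagent + intermediate C → side product B (k = 0.0550 L mol⁻¹ s⁻¹)

In this flask reagent stands at 60.6 % of its charge at 40.0 min, and the share there is 47.1 % against the 43.8 % reckoned from the crossing level. The same step on the neighbouring flask with 0.019 M reagent starts from 70.9 %, takes mean reagent as 0.0117 M and reckons 79.9 %; that flask gives 80.7 %.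

The runs come from a simulation on assumed constants.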